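common to all: X 0.50 M (fed, over 8.0 s)
- north-east: D 0.15 M; E 50 mM; the very flask that is asked about, followed so far; the fed solution adds 1.0 times the starting volume
- north-west: D 0.15 M; E 100 mM; run made earlier; the fed solution adds 1.0 times the starting volume
- flask: D 0.150 M; E 50 mM; the fed solution adds 1.0 times the starting volume; time 5.0 min

north-east run (percent of the X charged)

| time / s | J / % | X / % |
|---|---|---|
| 10.0 | 7 | 95 |
| 20.0 | 15 | 85 |
| 30.0 | 23 | 79 |
| 50.0 | 35 | 65 |
| 80.0 | 47 | 51 |
| 90.0 | 56 | 45 |
| 120 | 65 | 31 |

north-west run (percent of the X charged)

| time / min | J / % | X / % |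
|---|---|---|
| 0.250 | 19 | 80 |
| 0.417 | 32 | 68 |
| 0.667 | 47 | 48 |
| 1.00 | 65 | 32 |
| 1.50 | 78 | 21 |
| 2.50 | 93 | 9 |
| 4.00 | 96 | 4 |

(readings scatter by 1.5 percentage points)

- charges are per starting volume, the dose included; the dosed solution carries all of it
- the average divides the monomer in chains by the number of chains begun, living and dead together
- the earlier runs do not show the number of chains; that part of a forecast is a guess

- whether the average number of monomer units in a chain (chains begun, living or dead) reaches 3.0 by 5.0 min (no / yes)
- average number of monomer units in a chain (chains begun, living or dead) at 5.0 min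

**Slow monomer.** X leaves the north-east flask slowly: 31 % of its charge still stands at 120 s, long after the 8.0 s feed has ended. For a first-order loss, the rate constant is the logarithm of charge over remainder, divided by time. That gives 0.00976 s⁻¹ here and 0.0190 s⁻¹ in the north-west run at 1.00 min.

**Setting the order.** The north-west constant is twice the north-east one, and its [E] is twice as well. So I read X as pseudo-first-order, with a constant that follows the growing ends, which begin from E.

**Chain ratio.** The length asked divides monomer in chains by chains begun, dead ones included. The readings do not show chains, so I guess one per E. Then X charged per E charged gives 10.0, the chain ratio. The length is this ratio times J's share of the charge once E has begun its chains, and longer before that.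

**My reckoning.** A length of 3.0 needs J at 30.0 %, and the north-east run reads 35 % at 50.0 s, so I say yes. With [E] halved, the north-east flask at 5.0 min should stand about where the north-west run stood at 2.50 min, a time shorter by twice, with X at 9 %. That makes the length 9.10.

**The forecast.** It says yes and 8.8, within 7 to 10.5, “Assuming one per E, with dying chains not restarted”, which is below my figure.

**The flask.** The north-east flask answers yes, reaching 3.0 at 0.640 min, and gives 9.06 at 5.0 min. The chain ratio times J at 90.6 % gives 9.06, with E at 0.0155 % of its charge.

    X → L (k = 1.20 × 10⁻⁴ s⁻¹)
    X + E → G + J (k = 0.340 M⁻¹ s⁻¹)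
    G + D → Z (k = 0.0160 M⁻¹ s⁻¹)
    X + G → J + G, rate k4*[G]*[X] (k = 0.390 M⁻¹ s⁻¹)

Step X + E → G + J has 98 % of its turnover up to 5.0 min behind it by 1.00 min, whereas step X + G → J + G reaches half of its own turnover up to 5.0 min at 1.32 min. The loss of G to Z reaches half of its turnover at 2.39 min, and at 5.00 min G is 0.0181 M beside Z at 0.00691 M. In the north-west run, the same ratio with one chain per E gives 4.80 from J at 96 % at 4.00 min.

(The runs are calculated from invented constants; noise was put on by code.)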